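## The problem

The target is an achiral pentaphenol. Ring A is hexasubstituted (C1 OMe, C2 H, C3 OH, C4 and C6 4-hydroxybenzyl, C5 a two-carbon bridge). The bridge leads to ring B, a 1,3,5-trisubstituted benzene carrying a hydroxyl and a third 4-hydroxybenzyl group. There is no stereocentre, so nothing has to be controlled in space, and the whole difficulty is regiochemical. Ring A carries five contiguous substituents, and its two oxygens differ only in that C1 is methylated and C3 is free, on a ring that is otherwise symmetric about the C2–C5 axis. Benzylating a preformed resorcinol would have to avoid the most nucleophilic position C2 and stop at two groups, so ring A is better assembled with its substituents already in place. The free phenols, and above all the 4-hydroxybenzyl units, are prone to oxidation and to quinone methide chemistry under acid. They are therefore carried as benzyl ethers and released together at the very end. The structural feature that opens the route is that the C4 benzylic carbon lies ortho to the C3 hydroxyl and para to the C1 oxygen, the place of the carboxyl carbon in a 2,4-dihydroxybenzoate. Ring A then reads as a folded tetraketide chain (carboxyl carbon, C4, C3, C2, C1, C6, C5) that closes by a C4–C5 aldol. The carboxyl and the C3 oxygen can be tied together in a dioxinone, which leaves the C1 hydroxyl as the only free phenol when the ring forms.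

## Retrosynthesis

Target 26 is traced back to its tetrabenzyl ether 25 by cutting four O–benzyl bonds. One hydrogenolysis then frees every masked phenol in the last step, and no phenol has to survive the carbanion chemistry that precedes it.

In 25 the bond between the C4 benzylic carbon and its aryl ring is cut after the CH2 is raised to a ketone, giving ortho-hydroxy benzophenone 23. This is preferred over a Friedel–Crafts benzylation of ring A, which would not distinguish C4 from C2. Ketone 23 arises from benzodioxinone 21 and 4-(benzyloxy)phenylmagnesium bromide 22. The forward reaction must stop after one addition, and the phenoxide released on ring opening should ensure that. The deoxygenation to 25 passes through aryl ethyl carbonate 24 and uses the neighbouring C3 hydroxyl.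

Benzodioxinone 21 is the methyl ether of phenol 20, so only the O–CH3 bond is cut. No selectivity is asked of the methylation, because 20 has a single free hydroxyl (C1) while the C3 oxygen is locked in the acetonide.

Resorcylate 20 is opened at the C4–C5 bond to diketo-dioxinone 18. This cut removes the only ring that has to be built and turns a hexasubstituted benzene into a linear chain with all substituents at their future positions. The forward step, an aldol through cyclic adduct 19 followed by dehydration and enolisation, must favour C- over O-cyclisation and one fold over the others.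

Chain 18 is cut between the benzyl-bearing carbon (future C6) and the distal carbonyl (future C5). This gives keto-dioxinone 7, used as its dianion 17, and N-methoxy-N-methylamide 16. The cut is the most convergent one, since it separates the ring A half from the whole ring B half, and it puts the C6 benzyl group in place with no separate alkylation. The forward Claisen condensation must take place at the α' carbanion of 17 and stop at the ketone stage.

Keto-dioxinone 7 is cut between the future C2 and C1 into commercial dioxinone 4, used as its lithium dienolate 6, and acyl imidazole 5. Imidazolide 5 is made in the flask from acid 3, which comes from 3-(4-hydroxyphenyl)propanoic acid 1 through benzyl ester 2. The forward reaction is a γ-selective C-acylation of 6.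

Amide 16 comes from ethyl ester 15. Ester 15 is cut at the bond between ring B and the bridge into aryl bromide 13 and the commercial zinc homoenolate 14. This installs the three-carbon acyl arm at the right oxidation level in one coupling, where a Heck reaction would add an alkene reduction.

Bromide 13 is cut at the ring B to CH2 bond after raising the CH2 to the carbinol 12. Carbinol 12 comes from aryllithium 11, made from dibromide 9, and 4-(benzyloxy)benzaldehyde 10. Dibromide 9 is the benzyl ether of 3,5-dibromophenol 8. The two equivalent bromines of 9 make the mono-exchange a matter of stoichiometry alone.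

## Roads not taken

Alternative 1: Ring A would be kept intact and the C5–bridge and C6–benzylic bonds cut together.
- Forward step: CsF would turn 5-(benzyloxy)-6-[4-(benzyloxy)benzyl]-3-methoxy-2-(trimethylsilyl)phenyl trifluoromethanesulfonate A2 into the aryne 4-(benzyloxy)-3-[4-(benzyloxy)benzyl]-6-methoxy-1,2-didehydrobenzene A3. This would insert into the C–C bond of methyl 3-[4-(benzyloxy)phenyl]-3-oxopropanoate A4 to give methyl 2-{3-(benzyloxy)-2-[4-(benzyloxy)benzyl]-6-[4-(benzyloxy)benzoyl]-5-methoxyphenyl}acetate A1.
- Merits: two adjacent C–C bonds form in one mild operation. The C1 methoxy group steers the enolate to the remote aryne carbon C5, so the aroyl group lands on C6 as required.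
- Weak points: A2 is already a pentasubstituted benzene with differentiated oxygens and the C4 benzyl group in place, so the substitution problem of ring A is moved and not solved. The enolate has to attack the aryne carbon next to that benzyl group. After the key step the bridge is only an acetate arm, which still needs reduction, a carbonyl addition of a ring B organometal and a deoxygenation, beside the reduction of the C6 ketone.
- Comparison: it avoids the dianion Claisen condensation and the opening of a hindered lactone, and it is convergent in the aroyl piece. Against this the chosen plan sets a ring A whose substitution pattern follows from the chain by construction, and a bridge that arrives complete with ring B.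

Alternative 2: The C4 and C6 benzylic bonds and the C5–bridge bond would all be cut at once.
- Forward step: Pd(OAc)2, tri(2-furyl)phosphine, norbornene and Cs2CO3 would combine 1-(benzyloxy)-3-iodo-5-methoxybenzene A6, two equivalents of 1-(benzyloxy)-4-(chloromethyl)benzene A7 and the styrene 1-(benzyloxy)-3-[4-(benzyloxy)benzyl]-5-ethenylbenzene A8 in a Catellani reaction. The product would be 1-(benzyloxy)-2,4-bis[4-(benzyloxy)benzyl]-3-[(E)-2-{3-(benzyloxy)-5-[4-(benzyloxy)benzyl]phenyl}ethenyl]-5-methoxybenzene A5.
- Merits: in step economy this road is clearly better. A8 is one coupling away from bromide 13, the oxygens are differentiated from the start in A6, and a single hydrogenation of A5 would saturate the alkene and remove all benzyl groups to give 26.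
- Weak points: each ortho C–H of A6 lies between the iodide and an alkoxy group. Norbornene-mediated ortho alkylation normally fails at positions flanked by a meta substituent, and here it would have to succeed twice. Benzyl chlorides also add directly to zerovalent palladium and can benzylate the styrene or homocouple, so four components would have to find one order of events.
- Comparison: the chosen plan is about twice as long. What it sets against this is that every bond is made by a reaction with direct precedent on the same substrate class, and that no step depends on forcing a catalyst beyond its known steric limit.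

Alternative 3: The future C4–C5 and C1–C2 bonds would be cut, building ring A at the cyclohexane-1,3-dione level.
- Forward step: KOtBu would add the internal enolate of 4-[4-(benzyloxy)phenyl]butan-2-one A11 to methyl (E)-2-[4-(benzyloxy)benzyl]-5-{3-(benzyloxy)-5-[4-(benzyloxy)benzyl]phenyl}pent-2-enoate A10. The methyl enolate would then close onto the ester to give all-trans 4,6-bis[4-(benzyloxy)benzyl]-5-(2-{3-(benzyloxy)-5-[4-(benzyloxy)benzyl]phenyl}ethyl)cyclohexane-1,3-dione A9.
- Merits: both benzyl groups and the bridge come from simple open-chain pieces. The three centres of A9 are erased on aromatisation. An oxidative aromatisation in methanol could in principle give the monomethyl ether directly and meet the chosen route at 25, with no Grignard opening and no ketone deoxygenation. In that respect its endgame is shorter.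
- Weak points: A10 is a trisubstituted, α-branched enoate and a poor Michael acceptor. The more substituted enolate of A11 has to react in preference to the methyl enolate, otherwise a benzyl group ends up between the two carbonyls. The dehydrogenation must be carried out on a molecule with five electron-rich rings and many benzylic C–H bonds.
- Comparison: the chosen plan reaches the aromatic oxidation level by loss of water alone and differentiates the two oxygens through the acetonide, at the price of two extra steps after ring formation.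

Key step: step 9

Remark on the chemistry: the target has no stereocentre. The centres that appear on the way (in 12, 18 and 19) are formed without control and are removed by later steps. Reagents 14 and 22 are taken as commercial THF solutions.

## Steps

Step 1
Reactants: 1 3-(4-hydroxyphenyl)propanoic acid
Product: 3 3-[4-(benzyloxy)phenyl]propanoic acid, via benzyl 3-[4-(benzyloxy)phenyl]propanoate 2 (not isolated)
Conditions: BnBr (2.3 equiv), K2CO3, DMF, 60 °C; then 2 M NaOH, MeOH/THF, 60 °C; HCl work-up
Reagents that add atoms: benzyl bromide, BrCc1ccccc1; sodium hydroxide, [Na+].[OH-]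
Why: Williamson alkylation of phenoxide and carboxylate followed by saponification of the benzyl ester; the aryl benzyl ether is inert to aqueous hydroxide.

Step 2
Reactants: 3 3-[4-(benzyloxy)phenyl]propanoic acid; 4 2,2,6-trimethyl-4H-1,3-dioxin-4-one
Product: 7 6-{4-[4-(benzyloxy)phenyl]-2-oxobutyl}-2,2-dimethyl-4H-1,3-dioxin-4-one, via acyl imidazole 5 (not isolated), via lithium dienolate 6 (not isolated)
Conditions: 3, 1,1'-carbonyldiimidazole, THF, 23 °C; added to 4 (2.2 equiv) + LiN(SiMe3)2 (2.2 equiv), THF, −78 → −30 °C; aq. NH4Cl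
Reagents that add atoms: none
Why: Vinylogous Claisen condensation: the lithium dienolate of the dioxinone is acylated at its γ-carbon by the imidazolide, and the second equivalent of dienolate deprotonates the more acidic product, which should suppress double acylation.

Step 3
Reactants: 8 3,5-dibromophenol
Product: 9 1-(benzyloxy)-3,5-dibromobenzene
Conditions: BnBr, K2CO3, acetone, 56 °C
Reagents that add atoms: benzyl bromide, BrCc1ccccc1
Why: Williamson ether synthesis on an acidic, unhindered phenol.

Step 4
Reactants: 9 1-(benzyloxy)-3,5-dibromobenzene; 10 4-(benzyloxy)benzaldehyde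
Product: 12 [3-(benzyloxy)-5-bromophenyl][4-(benzyloxy)phenyl]methanol (racemic), via [3-(benzyloxy)-5-bromophenyl]lithium 11 (not isolated)
Conditions: n-BuLi (1.05 equiv), Et2O, −78 °C; then 10, −78 → 0 °C; aq. NH4Cl
Reagents that add atoms: none
Why: Bromine–lithium exchange on one of two equivalent bromides is fast at −78 °C and the electron-rich aryllithium should not exchange a second time; 1,2-addition to the aldehyde gives a racemic carbinol whose centre is removed in step 5.

Step 5
Reactants: 12 [3-(benzyloxy)-5-bromophenyl][4-(benzyloxy)phenyl]methanol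
Product: 13 1-(benzyloxy)-3-[4-(benzyloxy)benzyl]-5-bromobenzene
Conditions: Et3SiH, CF3CO2H, CH2Cl2, 0 °C
Reagents that add atoms: none
Why: Ionic hydrogenation: acid ionises the doubly benzylic alcohol to a cation stabilised by the para-benzyloxyphenyl ring and the silane delivers hydride; aryl bromide and aryl benzyl ethers should survive brief exposure at 0 °C.

Step 6
Reactants: 13 1-(benzyloxy)-3-[4-(benzyloxy)benzyl]-5-bromobenzene; 14 (3-ethoxy-3-oxopropyl)zinc bromide
Product: 15 ethyl 3-{3-(benzyloxy)-5-[4-(benzyloxy)benzyl]phenyl}propanoate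
Conditions: Pd(OAc)2 (2 mol %), 2-dicyclohexylphosphino-2',6'-dimethoxybiphenyl (4 mol %), THF, 50 °C
Reagents that add atoms: none
Why: Negishi coupling of an aryl bromide with a primary alkylzinc bromide; the bulky biarylphosphine favours reductive elimination over β-hydride elimination, and the ester and benzyl ethers are inert to the organozinc.

Step 7
Reactants: 15 ethyl 3-{3-(benzyloxy)-5-[4-(benzyloxy)benzyl]phenyl}propanoate
Product: 16 3-{3-(benzyloxy)-5-[4-(benzyloxy)benzyl]phenyl}-N-methoxy-N-methylpropanamide
Conditions: MeNH(OMe)·HCl, iPrMgCl, THF, −20 → 0 °C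
Reagents that add atoms: N,O-dimethylhydroxylamine hydrochloride, CNOC.Cl
Why: Direct aminolysis of the ester by the chloromagnesium amide of N,O-dimethylhydroxylamine; the chelated tetrahedral intermediate prevents further addition.

Step 8
Reactants: 7 6-{4-[4-(benzyloxy)phenyl]-2-oxobutyl}-2,2-dimethyl-4H-1,3-dioxin-4-one; 16 3-{3-(benzyloxy)-5-[4-(benzyloxy)benzyl]phenyl}-N-methoxy-N-methylpropanamide
Product: 18 6-{3-[4-(benzyloxy)benzyl]-6-{3-(benzyloxy)-5-[4-(benzyloxy)benzyl]phenyl}-2,4-dioxohexyl}-2,2-dimethyl-4H-1,3-dioxin-4-one (racemic and labile at the carbon between the ketones), via dilithium dianion of the keto-dioxinone 17 (not isolated)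
Conditions: 7 (1.3 equiv), LiN(iPr)2 (2.7 equiv), THF, −78 → −40 °C; then 16, −78 → −20 °C; cold aq. NH4Cl; used after a short silica plug
Reagents that add atoms: none
Why: Crossed Claisen condensation of a 1,3-dicarbonyl dianion: the amide base removes first the proton between dioxinone and ketone and then an α' proton, and the more basic α' carbanion attacks the N-methoxy-N-methylamide, whose chelated adduct releases the 1,3-diketone only on quench, so over-addition and quenching of the dianion by product should not occur.

Step 9
Reactants: 18 6-{3-[4-(benzyloxy)benzyl]-6-{3-(benzyloxy)-5-[4-(benzyloxy)benzyl]phenyl}-2,4-dioxohexyl}-2,2-dimethyl-4H-1,3-dioxin-4-one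
Product: 20 6-[4-(benzyloxy)benzyl]-5-(2-{3-(benzyloxy)-5-[4-(benzyloxy)benzyl]phenyl}ethyl)-7-hydroxy-2,2-dimethyl-4H-benzo[d][1,3]dioxin-4-one, via cyclic aldol adduct 19 (not isolated)
Conditions: Et3N (5 equiv), CH2Cl2, 23 °C
Reagents that add atoms: none
Why: Triethylamine removes a proton from the CH2 between the dioxinone and the first ketone, and the resulting vinylogous enolate attacks the distal ketone through the dioxinone α-carbon to give aldol adduct 19; E1cB loss of the new hydroxyl against the acidic ring-fusion hydrogen and enolisation of the remaining ring ketone through the hydrogen on the benzyl-bearing carbon then aromatise ring A. The closest known reaction type is the base-induced biomimetic aldol aromatisation of diketo-dioxinones to acetonide-protected resorcylates, modelled on the folding of a tetraketide in resorcylate biosynthesis. Ring A closes in a 6-(enolexo)-exo-trig mode, since the enolate double bond (carboxyl carbon to C4) lies outside the new ring and the oxygen of the attacked carbonyl is exocyclic. No stereocentre is set: the labile centre of 18 and the three centres of 19 all become sp2 carbons, so their configuration is immaterial. The step needs C-cyclisation over O-cyclisation and one fold among several, and the dioxinone should secure both, because its lactone carbonyl is held trans to the side chain across the ring double bond and cannot be reached by any enolate carbon or enol oxygen, which leaves the closure from the dioxinone α-carbon onto the distal ketone as the only six-membered carbocycle available. A mild amine base in the absence of acid should keep the acid-promoted pyranone closure (enol oxygen onto the dioxinone β-carbon) out of play. The benzyl group on the carbon between the ketones lowers the enol content of the 1,3-diketone, which should keep the distal carbonyl electrophilic, and it ends on C6 between the free hydroxyl and the bridge. The product holds the C3 oxygen in the acetonide and shows the C1 hydroxyl free, which is the differentiation that step 10 uses.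

Step 10
Reactants: 20 6-[4-(benzyloxy)benzyl]-5-(2-{3-(benzyloxy)-5-[4-(benzyloxy)benzyl]phenyl}ethyl)-7-hydroxy-2,2-dimethyl-4H-benzo[d][1,3]dioxin-4-one
Product: 21 6-[4-(benzyloxy)benzyl]-5-(2-{3-(benzyloxy)-5-[4-(benzyloxy)benzyl]phenyl}ethyl)-7-methoxy-2,2-dimethyl-4H-benzo[d][1,3]dioxin-4-one
Conditions: MeI, K2CO3, acetone, 40 °C
Reagents that add atoms: iodomethane, CI
Why: Williamson methylation of the only free phenol; carbonate in an aprotic solvent should not open the dioxinone.

Step 11
Reactants: 21 6-[4-(benzyloxy)benzyl]-5-(2-{3-(benzyloxy)-5-[4-(benzyloxy)benzyl]phenyl}ethyl)-7-methoxy-2,2-dimethyl-4H-benzo[d][1,3]dioxin-4-one; 22 4-(benzyloxy)phenylmagnesium bromide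
Product: 23 {3-[4-(benzyloxy)benzyl]-2-(2-{3-(benzyloxy)-5-[4-(benzyloxy)benzyl]phenyl}ethyl)-6-hydroxy-4-methoxyphenyl}[4-(benzyloxy)phenyl]methanone
Conditions: 22 (3 equiv), THF, 0 → 23 °C; aq. NH4Cl
Reagents that add atoms: none
Why: Grignard addition to the lactone carbonyl of a salicylate acetonide: the tetrahedral intermediate collapses with loss of acetone to the magnesium phenoxide of the ortho-hydroxy ketone, whose chelated, vinylogous carboxylate character should stop a second addition; the excess reagent allows for the equivalent taken up by the released acetone.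

Step 12
Reactants: 23 {3-[4-(benzyloxy)benzyl]-2-(2-{3-(benzyloxy)-5-[4-(benzyloxy)benzyl]phenyl}ethyl)-6-hydroxy-4-methoxyphenyl}[4-(benzyloxy)phenyl]methanone
Product: 25 2,4-bis[4-(benzyloxy)benzyl]-3-(2-{3-(benzyloxy)-5-[4-(benzyloxy)benzyl]phenyl}ethyl)-5-methoxyphenol, via aryl ethyl carbonate 24 (not isolated)
Conditions: ClCO2Et, Et3N, THF, 0 °C; then NaBH4, H2O, 0 → 23 °C
Reagents that add atoms: none
Why: ortho-Hydroxyl-assisted deoxygenation of an aryl ketone: borohydride reduces the ketone of the carbonate, the alkoxide takes over the carbonate group, 1,4-elimination gives an ortho-quinone methide, and a second hydride adds to its benzylic carbon; benzyl and methyl ethers are untouched.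

Step 13
Reactants: 25 2,4-bis[4-(benzyloxy)benzyl]-3-(2-{3-(benzyloxy)-5-[4-(benzyloxy)benzyl]phenyl}ethyl)-5-methoxyphenol
Product: 26 2,4-bis(4-hydroxybenzyl)-3-{2-[3-hydroxy-5-(4-hydroxybenzyl)phenyl]ethyl}-5-methoxyphenol
Conditions: H2 (1 atm), 10% Pd/C, EtOAc/MeOH, 23 °C
Reagents that add atoms: none
Why: Hydrogenolysis of four aryl benzyl ethers over palladium on carbon; the diarylmethane and bibenzyl C–C bonds and the aryl methyl ether are stable under these conditions.

## Compound list

1 | 3-(4-hydroxyphenyl)propanoic acid | OC(=O)CCc1ccc(O)cc1 | starting material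
2 | benzyl 3-[4-(benzyloxy)phenyl]propanoate (not isolated) | O=C(CCc1ccc(OCc2ccccc2)cc1)OCc1ccccc1 | intermediate
3 | 3-[4-(benzyloxy)phenyl]propanoic acid | OC(=O)CCc1ccc(OCc2ccccc2)cc1 | intermediate
4 | 2,2,6-trimethyl-4H-1,3-dioxin-4-one | CC1=CC(=O)OC(C)(C)O1 | starting material
5 | 3-[4-(benzyloxy)phenyl]-1-(1H-imidazol-1-yl)propan-1-one (acyl imidazole; not isolated) | O=C(CCc1ccc(OCc2ccccc2)cc1)n1ccnc1 | intermediate
6 | lithium 2,2-dimethyl-6-methylidene-6H-1,3-dioxin-4-olate (dienolate of 4; not isolated) | [Li+].C=C1C=C([O-])OC(C)(C)O1 | intermediate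
7 | 6-{4-[4-(benzyloxy)phenyl]-2-oxobutyl}-2,2-dimethyl-4H-1,3-dioxin-4-one | CC1(C)OC(=O)C=C(CC(=O)CCc2ccc(OCc3ccccc3)cc2)O1 | intermediate
8 | 3,5-dibromophenol | Oc1cc(Br)cc(Br)c1 | starting material
9 | 1-(benzyloxy)-3,5-dibromobenzene | Brc1cc(Br)cc(OCc2ccccc2)c1 | intermediate
10 | 4-(benzyloxy)benzaldehyde | O=Cc1ccc(OCc2ccccc2)cc1 | starting material
11 | [3-(benzyloxy)-5-bromophenyl]lithium (not isolated) | [Li]c1cc(Br)cc(OCc2ccccc2)c1 | intermediate
12 | [3-(benzyloxy)-5-bromophenyl][4-(benzyloxy)phenyl]methanol (racemic) | OC(c1ccc(OCc2ccccc2)cc1)c1cc(Br)cc(OCc2ccccc2)c1 | intermediate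
13 | 1-(benzyloxy)-3-[4-(benzyloxy)benzyl]-5-bromobenzene | Brc1cc(Cc2ccc(OCc3ccccc3)cc2)cc(OCc2ccccc2)c1 | intermediate
14 | (3-ethoxy-3-oxopropyl)zinc bromide | CCOC(=O)CC[Zn]Br | starting material
15 | ethyl 3-{3-(benzyloxy)-5-[4-(benzyloxy)benzyl]phenyl}propanoate | CCOC(=O)CCc1cc(OCc2ccccc2)cc(Cc2ccc(OCc3ccccc3)cc2)c1 | intermediate
16 | 3-{3-(benzyloxy)-5-[4-(benzyloxy)benzyl]phenyl}-N-methoxy-N-methylpropanamide | CON(C)C(=O)CCc1cc(OCc2ccccc2)cc(Cc2ccc(OCc3ccccc3)cc2)c1 | intermediate
17 | dilithium 6-{4-[4-(benzyloxy)phenyl]-2-oxidobut-2-en-1-ylidene}-2,2-dimethyl-6H-1,3-dioxin-4-olate (dianion of 7; not isolated) | [Li+].[Li+].CC1(C)OC([O-])=CC(=CC([O-])=CCc2ccc(OCc3ccccc3)cc2)O1 | intermediate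
18 | 6-{3-[4-(benzyloxy)benzyl]-6-{3-(benzyloxy)-5-[4-(benzyloxy)benzyl]phenyl}-2,4-dioxohexyl}-2,2-dimethyl-4H-1,3-dioxin-4-one (racemic, labile centre) | CC1(C)OC(=O)C=C(CC(=O)C(Cc2ccc(OCc3ccccc3)cc2)C(=O)CCc2cc(OCc3ccccc3)cc(Cc3ccc(OCc4ccccc4)cc3)c2)O1 | intermediate
19 | 6-[4-(benzyloxy)benzyl]-5-(2-{3-(benzyloxy)-5-[4-(benzyloxy)benzyl]phenyl}ethyl)-5-hydroxy-2,2-dimethyl-4a,5-dihydro-4H-benzo[d][1,3]dioxine-4,7(6H)-dione (mixture of diastereomers; not isolated) | CC1(C)OC(=O)C2C(O1)=CC(=O)C(Cc3ccc(OCc4ccccc4)cc3)C2(O)CCc2cc(OCc3ccccc3)cc(Cc3ccc(OCc4ccccc4)cc3)c2 | intermediate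
20 | 6-[4-(benzyloxy)benzyl]-5-(2-{3-(benzyloxy)-5-[4-(benzyloxy)benzyl]phenyl}ethyl)-7-hydroxy-2,2-dimethyl-4H-benzo[d][1,3]dioxin-4-one | CC1(C)OC(=O)c2c(O1)cc(O)c(Cc3ccc(OCc4ccccc4)cc3)c2CCc2cc(OCc3ccccc3)cc(Cc3ccc(OCc4ccccc4)cc3)c2 | intermediate
21 | 6-[4-(benzyloxy)benzyl]-5-(2-{3-(benzyloxy)-5-[4-(benzyloxy)benzyl]phenyl}ethyl)-7-methoxy-2,2-dimethyl-4H-benzo[d][1,3]dioxin-4-one | CC1(C)OC(=O)c2c(O1)cc(OC)c(Cc3ccc(OCc4ccccc4)cc3)c2CCc2cc(OCc3ccccc3)cc(Cc3ccc(OCc4ccccc4)cc3)c2 | intermediate
22 | 4-(benzyloxy)phenylmagnesium bromide | Br[Mg]c1ccc(OCc2ccccc2)cc1 | starting material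
23 | {3-[4-(benzyloxy)benzyl]-2-(2-{3-(benzyloxy)-5-[4-(benzyloxy)benzyl]phenyl}ethyl)-6-hydroxy-4-methoxyphenyl}[4-(benzyloxy)phenyl]methanone | COc1cc(O)c(C(=O)c2ccc(OCc3ccccc3)cc2)c(CCc2cc(OCc3ccccc3)cc(Cc3ccc(OCc4ccccc4)cc3)c2)c1Cc1ccc(OCc2ccccc2)cc1 | intermediate
24 | 2-[4-(benzyloxy)benzoyl]-4-[4-(benzyloxy)benzyl]-3-(2-{3-(benzyloxy)-5-[4-(benzyloxy)benzyl]phenyl}ethyl)-5-methoxyphenyl ethyl carbonate (not isolated) | CCOC(=O)Oc1cc(OC)c(Cc2ccc(OCc3ccccc3)cc2)c(CCc2cc(OCc3ccccc3)cc(Cc3ccc(OCc4ccccc4)cc3)c2)c1C(=O)c1ccc(OCc2ccccc2)cc1 | intermediate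
25 | 2,4-bis[4-(benzyloxy)benzyl]-3-(2-{3-(benzyloxy)-5-[4-(benzyloxy)benzyl]phenyl}ethyl)-5-methoxyphenol | COc1cc(O)c(Cc2ccc(OCc3ccccc3)cc2)c(CCc2cc(OCc3ccccc3)cc(Cc3ccc(OCc4ccccc4)cc3)c2)c1Cc1ccc(OCc2ccccc2)cc1 | intermediate
26 | 2,4-bis(4-hydroxybenzyl)-3-{2-[3-hydroxy-5-(4-hydroxybenzyl)phenyl]ethyl}-5-methoxyphenol | COc1cc(O)c(Cc2ccc(O)cc2)c(CCc2cc(O)cc(Cc3ccc(O)cc3)c2)c1Cc1ccc(O)cc1 | target

## Step count and risks

Total step count: 13. Longest linear sequence: 11 steps (steps 3 to 13, from 3,5-dibromophenol 8). The second branch (steps 1 and 2) joins at step 8.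

Step 9 (key step). The closure may stall before or at the aldol adduct because the benzyl group next to the distal ketone crowds the carbonyl. Prolonged exposure to base could then allow retro-Claisen cleavage of the 2-substituted 1,3-diketone or O-cyclisation. The fallback sets out from 18 and changes the order of events. Thermolysis in toluene at 110 °C with tert-butanol (loss of acetone, ketene trapping) should give the open-chain tert-butyl 6-[4-(benzyloxy)benzyl]-9-{3-(benzyloxy)-5-[4-(benzyloxy)benzyl]phenyl}-3,5,7-trioxononanoate F1. In F1 the nucleophilic carbon is a freely rotating β-keto ester methylene. Cs2CO3 in 2-propanol followed by acetic acid should close and aromatise it to tert-butyl 3-[4-(benzyloxy)benzyl]-2-(2-{3-(benzyloxy)-5-[4-(benzyloxy)benzyl]phenyl}ethyl)-4,6-dihydroxybenzoate F2. Trifluoroacetic acid, trifluoroacetic anhydride and acetone at 0 °C would then cleave the tert-butyl ester and form the acetonide, returning to the route at 20.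

Step 8. The α' carbanion of 17 is secondary and hindered, so proton transfer from the α-CH2 of amide 16 may compete with acylation. The product may also begin to cyclise on silica. The fallback sets out from 16 and 7 and replaces the Claisen condensation by an aldol addition and oxidation. Reduction of 16 with iBu2AlH at −78 °C should give 3-{3-(benzyloxy)-5-[4-(benzyloxy)benzyl]phenyl}propanal F3. Addition of dianion 17 to F3 at −78 °C should give 6-{3-[4-(benzyloxy)benzyl]-6-{3-(benzyloxy)-5-[4-(benzyloxy)benzyl]phenyl}-4-hydroxy-2-oxohexyl}-2,2-dimethyl-4H-1,3-dioxin-4-one F4. Oxidation of the β-hydroxy ketone with 2-iodoxybenzoic acid in ethyl acetate would come back to the route at 18.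

Step 11. Addition to a lactone carbonyl flanked by the C5 side chain may be slow, and the released acetone and any early collapse of the tetrahedral intermediate invite consumption of reagent and double addition. The fallback sets out from 21 and builds the benzylic carbon at the alcohol level. Reduction with iBu2AlH in CH2Cl2 at −78 °C (collapse of the hemiacetal with loss of acetone) should give 3-[4-(benzyloxy)benzyl]-2-(2-{3-(benzyloxy)-5-[4-(benzyloxy)benzyl]phenyl}ethyl)-6-hydroxy-4-methoxybenzaldehyde F5. Addition of 22 (2.5 equiv) should give {3-[4-(benzyloxy)benzyl]-2-(2-{3-(benzyloxy)-5-[4-(benzyloxy)benzyl]phenyl}ethyl)-6-hydroxy-4-methoxyphenyl}[4-(benzyloxy)phenyl]methanol F6. Ionic hydrogenation of F6 with Et3SiH and trifluoroacetic acid at 0 °C would come back to the route at 25 and bypass step 12.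

Step 12. Borohydride may cleave the carbonate before it reduces the hindered ketone, or the sequence may stop at the benzhydrol stage if carbonate transfer and elimination are slow. The fallback sets out from 23 and leaves the hydride and quinone-methide manifold for an acid-mediated one. Ionic hydrogenation of the ketone with excess Et3SiH in trifluoroacetic acid and CH2Cl2 at 23 °C proceeds through the strongly stabilised diarylmethyl cation. It would return to the route at 25 and makes no new compound. Partial loss of benzyl groups under these conditions would be harmless, because step 13 removes them all.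

Step 6. Transmetalation of the ester-stabilised alkylzinc may be slow, which would favour protodezincation and reduction of the aryl bromide. The fallback sets out from 13 and uses an alkene as the carbon nucleophile. A Heck reaction with ethyl acrylate (Pd(OAc)2, tri(o-tolyl)phosphine, Et3N, DMF, 100 °C) should give ethyl (E)-3-{3-(benzyloxy)-5-[4-(benzyloxy)benzyl]phenyl}prop-2-enoate F7. Conjugate reduction with NaBH4 and NiCl2·6H2O in MeOH/THF at 0 °C, which spares the benzyl ethers, would return to the route at 15.

## Further compounds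

F1 | step 9 | tert-butyl 6-[4-(benzyloxy)benzyl]-9-{3-(benzyloxy)-5-[4-(benzyloxy)benzyl]phenyl}-3,5,7-trioxononanoate | CC(C)(C)OC(=O)CC(=O)CC(=O)C(Cc1ccc(OCc2ccccc2)cc1)C(=O)CCc1cc(OCc2ccccc2)cc(Cc2ccc(OCc3ccccc3)cc2)c1
F2 | step 9 | tert-butyl 3-[4-(benzyloxy)benzyl]-2-(2-{3-(benzyloxy)-5-[4-(benzyloxy)benzyl]phenyl}ethyl)-4,6-dihydroxybenzoate | CC(C)(C)OC(=O)c1c(O)cc(O)c(Cc2ccc(OCc3ccccc3)cc2)c1CCc1cc(OCc2ccccc2)cc(Cc2ccc(OCc3ccccc3)cc2)c1
F3 | step 8 | 3-{3-(benzyloxy)-5-[4-(benzyloxy)benzyl]phenyl}propanal | O=CCCc1cc(OCc2ccccc2)cc(Cc2ccc(OCc3ccccc3)cc2)c1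
F4 | step 8 | 6-{3-[4-(benzyloxy)benzyl]-6-{3-(benzyloxy)-5-[4-(benzyloxy)benzyl]phenyl}-4-hydroxy-2-oxohexyl}-2,2-dimethyl-4H-1,3-dioxin-4-one (mixture of diastereomers) | CC1(C)OC(=O)C=C(CC(=O)C(Cc2ccc(OCc3ccccc3)cc2)C(O)CCc2cc(OCc3ccccc3)cc(Cc3ccc(OCc4ccccc4)cc3)c2)O1
F5 | step 11 | 3-[4-(benzyloxy)benzyl]-2-(2-{3-(benzyloxy)-5-[4-(benzyloxy)benzyl]phenyl}ethyl)-6-hydroxy-4-methoxybenzaldehyde | COc1cc(O)c(C=O)c(CCc2cc(OCc3ccccc3)cc(Cc3ccc(OCc4ccccc4)cc3)c2)c1Cc1ccc(OCc2ccccc2)cc1
F6 | step 11 | {3-[4-(benzyloxy)benzyl]-2-(2-{3-(benzyloxy)-5-[4-(benzyloxy)benzyl]phenyl}ethyl)-6-hydroxy-4-methoxyphenyl}[4-(benzyloxy)phenyl]methanol (racemic) | COc1cc(O)c(C(O)c2ccc(OCc3ccccc3)cc2)c(CCc2cc(OCc3ccccc3)cc(Cc3ccc(OCc4ccccc4)cc3)c2)c1Cc1ccc(OCc2ccccc2)cc1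
F0 | step 12 | none | none
F7 | step 6 | ethyl (E)-3-{3-(benzyloxy)-5-[4-(benzyloxy)benzyl]phenyl}prop-2-enoate | CCOC(=O)/C=C/c1cc(OCc2ccccc2)cc(Cc2ccc(OCc3ccccc3)cc2)c1
A1 | alternative 1 | methyl 2-{3-(benzyloxy)-2-[4-(benzyloxy)benzyl]-6-[4-(benzyloxy)benzoyl]-5-methoxyphenyl}acetate | COC(=O)Cc1c(C(=O)c2ccc(OCc3ccccc3)cc2)c(OC)cc(OCc2ccccc2)c1Cc1ccc(OCc2ccccc2)cc1
A2 | alternative 1 | 5-(benzyloxy)-6-[4-(benzyloxy)benzyl]-3-methoxy-2-(trimethylsilyl)phenyl trifluoromethanesulfonate | COc1cc(OCc2ccccc2)c(Cc2ccc(OCc3ccccc3)cc2)c(OS(=O)(=O)C(F)(F)F)c1[Si](C)(C)C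
A3 | alternative 1 | 4-(benzyloxy)-3-[4-(benzyloxy)benzyl]-6-methoxy-1,2-didehydrobenzene | COC1=CC(OCc2ccccc2)=C(Cc2ccc(OCc3ccccc3)cc2)C#C1
A4 | alternative 1 | methyl 3-[4-(benzyloxy)phenyl]-3-oxopropanoate | COC(=O)CC(=O)c1ccc(OCc2ccccc2)cc1
A5 | alternative 2 | 1-(benzyloxy)-2,4-bis[4-(benzyloxy)benzyl]-3-[(E)-2-{3-(benzyloxy)-5-[4-(benzyloxy)benzyl]phenyl}ethenyl]-5-methoxybenzene | COc1cc(OCc2ccccc2)c(Cc2ccc(OCc3ccccc3)cc2)c(/C=C/c2cc(OCc3ccccc3)cc(Cc3ccc(OCc4ccccc4)cc3)c2)c1Cc1ccc(OCc2ccccc2)cc1
A6 | alternative 2 | 1-(benzyloxy)-3-iodo-5-methoxybenzene | COc1cc(I)cc(OCc2ccccc2)c1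
A7 | alternative 2 | 1-(benzyloxy)-4-(chloromethyl)benzene | ClCc1ccc(OCc2ccccc2)cc1
A8 | alternative 2 | 1-(benzyloxy)-3-[4-(benzyloxy)benzyl]-5-ethenylbenzene | C=Cc1cc(OCc2ccccc2)cc(Cc2ccc(OCc3ccccc3)cc2)c1
A9 | alternative 3 | all-trans 4,6-bis[4-(benzyloxy)benzyl]-5-(2-{3-(benzyloxy)-5-[4-(benzyloxy)benzyl]phenyl}ethyl)cyclohexane-1,3-dione (meso) | O=C1CC(=O)[C@@H](Cc2ccc(OCc3ccccc3)cc2)[C@H](CCc2cc(OCc3ccccc3)cc(Cc3ccc(OCc4ccccc4)cc3)c2)[C@H]1Cc1ccc(OCc2ccccc2)cc1
A10 | alternative 3 | methyl (E)-2-[4-(benzyloxy)benzyl]-5-{3-(benzyloxy)-5-[4-(benzyloxy)benzyl]phenyl}pent-2-enoate | COC(=O)/C(Cc1ccc(OCc2ccccc2)cc1)=C/CCc1cc(OCc2ccccc2)cc(Cc2ccc(OCc3ccccc3)cc2)c1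
A11 | alternative 3 | 4-[4-(benzyloxy)phenyl]butan-2-one | CC(=O)CCc1ccc(OCc2ccccc2)cc1
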